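**Retrosynthetic overview**

1. The target is the C2-symmetric dehydrodimer of (2S)-naringenin; the only bond not already present in the monomer is C3'–C3''' between the two rings B.
2. Disconnection of C3'–C3''': oxidative ortho–ortho dehydrodimerisation of one monomer, (2S)-7-O-silylnaringenin, which joins two phenol carbons of like (nucleophilic) polarity through the phenoxyl radical; O7 is unmasked afterwards.
3. Enabling feature: C3' and C3''' are each ortho to the O4'–H phenol of a ring B whose para carbon C1' is blocked by C2 of ring C. In ring A, O5–H is locked in a hydrogen bond to the C4 carbonyl and the silylated O7 flanks C6 and C8. The twofold symmetry makes the union a homodimerisation.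
4. Ring order: rings A, B and C and both (S) centres come preformed from natural (2S)-naringenin; no ring is closed in the route, and base is avoided throughout so that ring C does not open.

Key step: step 2

Remark on the chemistry: both stereocentres of the target are (S), as in natural (2S)-naringenin, which is assumed to be bought enantiopure; 4'-hydroxyflavanones epimerise at C2 by base-induced ring opening, so every step is run under neutral or acidic conditions.

**Step 1**
Reactants: 1 (2S)-naringenin; 2 chlorotriisopropylsilane
Product: 3 (2S)-7-O-(triisopropylsilyl)naringenin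
Conditions: TIPSCl (1.05 equiv), imidazole (2.2 equiv), DMF, 0 °C to rt
Reagents that add atoms: chlorotriisopropylsilane, CC(C)[Si](Cl)(C(C)C)C(C)C
Why: Imidazole-promoted O-silylation of a phenol; O7–H, para to the C4 carbonyl, is the most acidic phenol and should react first with the bulky silyl chloride, O5–H is chelated to the carbonyl and inert, and imidazole is too weak a base to open ring C, so C2 should stay (S).

**Step 2**
Reactants: 3 (two molecules)
Product: 6 (2S,2''S)-7,7''-bis-O-(triisopropylsilyl)-3',3'''-binaringenin, via phenoxyl radical 4 (not isolated), via bis-dienone 5 (not isolated)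
Conditions: 9-mesityl-10-methylacridinium tetrafluoroborate (5 mol %), O2 (1 atm), (CF3)2CHOH, blue LEDs (450 nm), rt, stopped at partial conversion with recovery of 3
Reagents that add atoms: none
Why: The photoexcited acridinium oxidises the ring B phenol of 3 (the only phenol that is neither chelated nor silylated) by proton-coupled electron transfer to phenoxyl radical 4, with spin density on O4', C3'/C5' and the blocked C1', and O2 returns the acridinyl radical to the cation. The C3'–C3''' bond then forms either by combination of two radicals 4 or by attack of C3' of a second molecule of 3 on 4 followed by a further one-electron oxidation; both paths lead to dienone tautomer 5, which enolises irreversibly to the 2,2'-biphenol 6. The closest known reaction type is the catalytic aerobic (or peroxidase-type) oxidative ortho–ortho dehydrodimerisation of 4-alkylphenols, as in the coupling of tyrosine derivatives to dityrosines. No ring is closed and no stereocentre is created: C2 and C2'' are remote from the reacting carbons and should stay (S) in the non-basic medium, and the new biaryl axis carries only two ortho hydroxyls and rotates freely. The step needs chemoselectivity for ring B over ring A, which should be secured by the chelated O5–H, the conjugation of ring A with the C4 carbonyl and the triisopropylsilyl group flanking C6 and C8. It also needs carbon–carbon rather than carbon–oxygen or para coupling, favoured by the substituted C1' and the hydrogen-bonding solvent, while over-oxidation of the more electron-rich biphenol is limited by running to partial conversion and recycling 3.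

**Step 3**
Reactants: 6 (2S,2''S)-7,7''-bis-O-(triisopropylsilyl)-3',3'''-binaringenin
Product: 7 (2S,2''S)-3',3'''-binaringenin
Conditions: HF·pyridine, pyridine, THF, 0 °C to rt
Reagents that add atoms: none
Why: Fluoride-induced cleavage of aryl silyl ethers (desilylation); the O7–Si bonds are those of a vinylogous silyl ester and should cleave readily, while the buffered acidic medium forms no phenoxide that could open ring C, so both (S) centres should persist.

**Compound list**

1 | (2S)-naringenin, (2S)-5,7-dihydroxy-2-(4-hydroxyphenyl)chroman-4-one | O=C1C[C@@H](c2ccc(O)cc2)Oc2cc(O)cc(O)c21 | starting material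
2 | chlorotriisopropylsilane | CC(C)[Si](Cl)(C(C)C)C(C)C | starting material
3 | (2S)-7-O-(triisopropylsilyl)naringenin, (2S)-5-hydroxy-2-(4-hydroxyphenyl)-7-(triisopropylsilyloxy)chroman-4-one | O=C1C[C@@H](c2ccc(O)cc2)Oc2cc(O[Si](C(C)C)(C(C)C)C(C)C)cc(O)c21 | intermediate
4 | 4'-phenoxyl radical of 3 | O=C1C[C@@H](c2ccc([O])cc2)Oc2cc(O[Si](C(C)C)(C(C)C)C(C)C)cc(O)c21 | intermediate
5 | C3'–C3'''-linked bis(cyclohexa-2,4-dienone) keto tautomer of 6, (S) at C2 and C2'', the two new sp3 carbons undefined | O=C1C[C@@H](C2=CC(C3C=C([C@@H]4CC(=O)c5c(O)cc(O[Si](C(C)C)(C(C)C)C(C)C)cc5O4)C=CC3=O)C(=O)C=C2)Oc2cc(O[Si](C(C)C)(C(C)C)C(C)C)cc(O)c21 | intermediate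
6 | (2S,2''S)-7,7''-bis-O-(triisopropylsilyl)-3',3'''-binaringenin | O=C1C[C@@H](c2ccc(O)c(-c3cc([C@@H]4CC(=O)c5c(O)cc(O[Si](C(C)C)(C(C)C)C(C)C)cc5O4)ccc3O)c2)Oc2cc(O[Si](C(C)C)(C(C)C)C(C)C)cc(O)c21 | intermediate
7 | (2S,2''S)-3',3'''-binaringenin, 2,2'-dihydroxybiphenyl carrying a (2S)-5,7-dihydroxy-4-oxochroman-2-yl group at C5 and at C5' | O=C1C[C@@H](c2ccc(O)c(-c3cc([C@@H]4CC(=O)c5c(O)cc(O)cc5O4)ccc3O)c2)Oc2cc(O)cc(O)c21 | target

**Total step count:** 3. **Longest linear sequence:** 3.

**Steps most likely to fail**

Step 2. The phenoxyl radical may be drained by over-oxidation of the more electron-rich biphenol to oligomers, by carbon–oxygen coupling, by attack on ring A, or by disproportionation to a quinone methide that erases C2. The fallback replaces the double C–H oxidation by a regiodefined reductive union of two aryl iodides. It sets out from 3: ortho-iodination of the ring B phenol with N-iodosuccinimide and catalytic p-toluenesulfonic acid in MeCN at 0 °C should give (2S)-3'-iodo-7-O-(triisopropylsilyl)naringenin F1, ring A being deactivated by the conjugated carbonyl and shielded at C6 and C8 by the silyl ether. Acetylation of both free phenols (Ac2O, pyridine, catalytic 4-(dimethylamino)pyridine) should give (2S)-4',5-di-O-acetyl-3'-iodo-7-O-(triisopropylsilyl)naringenin F2, so that no acidic O–H quenches the arylnickel intermediates. Reductive homocoupling with zerovalent nickel made in the flask (NiBr2(PPh3)2, Zn, Et4NI, THF, 50 °C, no base) should give (2S,2''S)-4',4''',5,5''-tetra-O-acetyl-7,7''-bis-O-(triisopropylsilyl)-3',3'''-binaringenin F3. Acid methanolysis of the four aryl acetates (HCl in MeOH, rt) comes back to the route at 6.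

Step 1. Site selectivity may be lost, with silylation also at O4' and formation of the bis-silyl ether. The fallback replaces direct selective silylation by exhaustive acylation and site-defined unmasking. It sets out from 1: peracetylation (Ac2O, pyridine) should give (2S)-naringenin triacetate F4. The most activated ester, on O7 para to the carbonyl, should be removed selectively by thiophenol with catalytic imidazole in N-methylpyrrolidone to give (2S)-4',5-di-O-acetylnaringenin F5. Silylation of its only free phenol (TIPSCl, imidazole, DMF) should give (2S)-4',5-di-O-acetyl-7-O-(triisopropylsilyl)naringenin F6. Acid methanolysis (HCl in MeOH, 0 °C to rt), which should spare the electron-poor aryl silyl ether, comes back to the route at 3.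

Step 3. Epimerisation at C2 and C2'' by ring opening may occur if phenoxides build up, or cleavage of the hindered silyl ethers may be incomplete, with loss of the air-sensitive hexaphenol on long handling. The fallback removes the unmasking step by a protecting-group-free dimerisation. It sets out from 1: unprotected (2S)-naringenin is exposed to the conditions of step 2 and should give, through the naringenin 4'-phenoxyl radical F7 and the unsilylated bis-dienone tautomer F8, the target 7 directly. It relies on the chelated O5–H and the carbonyl-conjugated O7–H to keep ring A out of the oxidation, at the price of lower chemoselectivity.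

**Further compounds**

F1 | step 2 | (2S)-3'-iodo-7-O-(triisopropylsilyl)naringenin | O=C1C[C@@H](c2ccc(O)c(I)c2)Oc2cc(O[Si](C(C)C)(C(C)C)C(C)C)cc(O)c21
F2 | step 2 | (2S)-4',5-di-O-acetyl-3'-iodo-7-O-(triisopropylsilyl)naringenin | O=C1C[C@@H](c2ccc(OC(C)=O)c(I)c2)Oc2cc(O[Si](C(C)C)(C(C)C)C(C)C)cc(OC(C)=O)c21
F3 | step 2 | (2S,2''S)-4',4''',5,5''-tetra-O-acetyl-7,7''-bis-O-(triisopropylsilyl)-3',3'''-binaringenin | O=C1C[C@@H](c2ccc(OC(C)=O)c(-c3cc([C@@H]4CC(=O)c5c(OC(C)=O)cc(O[Si](C(C)C)(C(C)C)C(C)C)cc5O4)ccc3OC(C)=O)c2)Oc2cc(O[Si](C(C)C)(C(C)C)C(C)C)cc(OC(C)=O)c21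
F4 | step 1 | (2S)-naringenin triacetate | O=C1C[C@@H](c2ccc(OC(C)=O)cc2)Oc2cc(OC(C)=O)cc(OC(C)=O)c21
F5 | step 1 | (2S)-4',5-di-O-acetylnaringenin | O=C1C[C@@H](c2ccc(OC(C)=O)cc2)Oc2cc(O)cc(OC(C)=O)c21
F6 | step 1 | (2S)-4',5-di-O-acetyl-7-O-(triisopropylsilyl)naringenin | O=C1C[C@@H](c2ccc(OC(C)=O)cc2)Oc2cc(O[Si](C(C)C)(C(C)C)C(C)C)cc(OC(C)=O)c21
F7 | step 3 | (2S)-naringenin 4'-phenoxyl radical | O=C1C[C@@H](c2ccc([O])cc2)Oc2cc(O)cc(O)c21
F8 | step 3 | C3'–C3'''-linked bis(cyclohexa-2,4-dienone) keto tautomer of 7 | O=C1C[C@@H](C2=CC(C3C=C([C@@H]4CC(=O)c5c(O)cc(O)cc5O4)C=CC3=O)C(=O)C=C2)Oc2cc(O)cc(O)c21
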